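**Plan**

1. Atom numbers are labdane numbers (decalin C1–C10, side chain C11–C16 on C9, C17 on C8, methyls on C4 and C10). Cuts, in order: the C17 acid back to a masked aldehyde; C11–C12 (sp3–sp2 coupling), with C9–H/C11–B back to an exocyclic C9=C11 methylene; that methylene and the C7=C8 alkene back to a leaving group on C11 (1,4-elimination); then C7–C8 and C9–C10 together by a [4+2] cycloaddition.
2. Enabling feature: ring B has oxygen on C6 and the C7=C8 alkene beside the quaternary ring-fusion carbon C10. C10=C5–C6(OSi)=C7 is therefore a 2-silyloxy diene lying on ring A, and C8≡C9 with its two one-carbon arms (C17, C11) is an alkyne dienophile.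
3. Forward: ring A is bought (β-cyclocitral) and made into the diene; ring B is closed by the Diels–Alder reaction; the formyl helper on C11 is reduced, acetylated and expelled; the side chain is joined by hydroboration and Suzuki coupling; acetylation, acetal hydrolysis and chlorite oxidation finish.
4. Stereochemistry: C10 from the chiral Lewis acid in the cycloaddition; C5 by equilibration next to the C6 ketone (trans ring fusion); C6 by hydride attack anti to the axial methyls; C9 by hydroboration anti to the C10 methyl; the 12E alkene from syn carboalumination.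
5. Helpers: silyl enol ether (activation; becomes the C6 oxygen), formyl group on C11 (regiocontrol; leaves as acetate), diethyl acetal (masked C17 acid; hydrolysed and oxidised last).

Key step: step 4

Remark: 1 and 5 are taken as purchased; the sense of induction of the (S)-catalyst in step 4 is a prediction by analogy with formyl dienophiles, and the antipodal catalyst would be used unchanged if the mirror-image adduct should predominate.

Step 1
Reactants: 1 β-cyclocitral
Product: 2 1-(2,6,6-trimethylcyclohex-1-en-1-yl)ethan-1-ol (racemic)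
Conditions: MeMgBr, Et2O, 0 °C
Reagents that add atoms: methylmagnesium bromide, C[Mg]Br
Why: Grignard 1,2-addition to the hindered enal carbonyl; the carbinol centre is racemic and is erased in step 2.

Step 2
Reactants: 2 carbinol
Product: 3 1-(2,6,6-trimethylcyclohex-1-en-1-yl)ethan-1-one
Conditions: Dess–Martin periodinane, NaHCO3, CH2Cl2, 0 °C to rt
Reagents that add atoms: none
Why: Dess–Martin oxidation of a secondary allylic alcohol to the methyl ketone; no stereocentre remains.

Step 3
Reactants: 3 methyl ketone
Product: 4 2-silyloxy diene (tert-butyldimethylsilyl enol ether of 3)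
Conditions: t-BuMe2SiOTf, Et3N, CH2Cl2, −78 to 0 °C
Reagents that add atoms: tert-butyldimethylsilyl triflate, CC(C)(C)[Si](C)(C)OS(=O)(=O)C(F)(F)F
Why: Soft enolisation (silyl triflate and amine) of a ketone whose only α-hydrogens are on the methyl group should give the cross-conjugated 2-silyloxy diene.

Step 4
Reactants: 4 2-silyloxy diene; 5 4,4-diethoxybut-2-ynal
Product: 6 (8aR)-4-[(tert-butyldimethylsilyl)oxy]-2-(diethoxymethyl)-5,5,8a-trimethyl-3,5,6,7,8,8a-hexahydronaphthalene-1-carbaldehyde
Conditions: (S)-1-(2-methylphenyl)-3,3-diphenyltetrahydro-1H,3H-pyrrolo[1,2-c][1,3,2]oxazaborole (20 mol %), HN(SO2CF3)2 (18 mol %), CH2Cl2, −78 to −40 °C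
Reagents that add atoms: none
Why: Proposed new method: the formyl oxygen of 5 binds to the chiral oxazaborolidinium ion, and the activated alkyne and the s-cis diene 4 then combine in an asynchronous, suprafacial [4π+2π] cycloaddition in which the enol-ether terminus C7 bonds first to the β-carbon C8 and the formyl-bearing carbon C9 closes onto the ring carbon C10. The closest known reaction types are the oxazaborolidinium-catalysed Diels–Alder reactions of 2-silyloxy dienes with formyl dienophiles, the chiral-boron-catalysed cycloadditions of alk-2-ynals, and the thermal cycloaddition of 1-vinyl-2,6,6-trimethylcyclohexenes with acetylenic dienophiles; what is new is their combination on a diene terminus that becomes quaternary. Ring B is the only ring closed, as a cyclohexa-1,4-diene, by intermolecular [4+2] addition across C7 and C10 with both σ-bonds made in one operation. The only new stereocentre, quaternary C10, is set by the catalyst, which shields one face of the bound alkynal while the bulky trimethylcyclohexene ring is turned away from the complexed formyl group, so that one face of C10 is offered to C9. The step needs regioselectivity, secured electronically (the C6 silyloxy group makes C7 the nucleophilic terminus and the formyl group makes C8 the electrophilic carbon) and sterically (the diethoxymethyl end meets the unhindered CH2 terminus), and it needs cycloaddition to outrun 1,2-addition to the aldehyde, which the preorganised s-cis diene favours by closing the second bond at once.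

Step 5
Reactants: 6 cycloadduct aldehyde
Product: 7 [(8aS)-4-[(tert-butyldimethylsilyl)oxy]-2-(diethoxymethyl)-5,5,8a-trimethyl-3,5,6,7,8,8a-hexahydronaphthalen-1-yl]methanol
Conditions: i-Bu2AlH, CH2Cl2, −78 °C
Reagents that add atoms: none
Why: 1,2-Reduction of the conjugated aldehyde by the aluminium hydride at low temperature should leave acetal, silyl enol ether and C10 untouched (the descriptor changes only through the priority rules).

Step 6
Reactants: 7 allylic alcohol
Product: 8 acetate of 7
Conditions: Ac2O, Et3N, 4-(dimethylamino)pyridine (cat.), CH2Cl2, 0 °C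
Reagents that add atoms: acetic anhydride, CC(=O)OC(C)=O
Why: Amine-catalysed acylation of the primary allylic alcohol turns the former activating group into a leaving group.

Step 7
Reactants: 8 allylic acetate
Product: 10 (4aR,8aR)-3-(diethoxymethyl)-4a,8,8-trimethyl-4-methylidene-4a,5,6,7,8,8a-hexahydronaphthalen-1(4H)-one, via keto acetate 9 (not isolated)
Conditions: Bu4NF, THF, 0 °C; then 1,8-diazabicyclo[5.4.0]undec-7-ene, rt
Reagents that add atoms: none
Why: Fluoride desilylation releases the C6 ketone, and vinylogous E1cB (1,4-) elimination of acetate from the C7 enolate through C8=C9 should give the cross-conjugated dienone with the exocyclic C9=C11 methylene, while C5, α to the ketone, equilibrates to the more stable trans ring fusion (H5 anti to the C10 methyl).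

Step 8
Reactants: 10 dienone
Product: 11 (1S,4aR,8aR)-3-(diethoxymethyl)-4a,8,8-trimethyl-4-methylidene-1,4,4a,5,6,7,8,8a-octahydronaphthalen-1-ol
Conditions: NaBH4, CeCl3·7H2O, EtOH, −40 to 0 °C
Reagents that add atoms: none
Why: Luche 1,2-reduction in which hydride should reach the C6 carbonyl from the face opposite the axial methyls on C4 and C10, giving the axial C6 hydroxyl cis to the C10 methyl (ethanol keeps the diethyl acetal unchanged).

Step 9
Reactants: 12 prop-2-yn-1-ol
Product: 14 (2E)-3-iodo-2-methylprop-2-en-1-ol, via alkenylalane 13 (not isolated)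
Conditions: bis(cyclopentadienyl)zirconium dichloride (cat.), Me3Al, CH2Cl2, 0 °C to rt; then I2, THF, −30 °C
Reagents that add atoms: trimethylaluminium, C[Al](C)C; iodine, II
Why: Zirconium-catalysed syn carboalumination (Negishi) puts methyl on the internal carbon and aluminium on the terminus, and iodinolysis with retention gives the E iodide.

Step 10
Reactants: 14 iodo alcohol
Product: 15 (2E)-3-iodo-2-methylprop-2-enal
Conditions: MnO2, CH2Cl2, rt
Reagents that add atoms: none
Why: MnO2 oxidation of an allylic alcohol to the enal without loss of alkene geometry.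

Step 11
Reactants: 15 iodo enal
Product: 16 (1E)-1-iodo-2-methylbuta-1,3-diene
Conditions: Ph3PCH3Br, KN(SiMe3)2, THF, −78 to 0 °C
Reagents that add atoms: methyltriphenylphosphonium bromide, C[P+](c1ccccc1)(c1ccccc1)c1ccccc1.[Br-]
Why: Wittig methylenation of the aldehyde, which does not touch the trisubstituted iodoalkene geometry.

Step 12
Reactants: 11 allylic alcohol; 16 (1E)-1-iodo-2-methylbuta-1,3-diene
Product: 18 (1S,4S,4aS,8aR)-3-(diethoxymethyl)-4a,8,8-trimethyl-4-[(2E)-3-methylpenta-2,4-dien-1-yl]-1,4,4a,5,6,7,8,8a-octahydronaphthalen-1-ol, via alkylborane 17 (not isolated)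
Conditions: 9-borabicyclo[3.3.1]nonane (2.5 equiv), THF, 0 °C to rt; then 16, [1,1′-bis(diphenylphosphino)ferrocene]PdCl2 (cat.), AsPh3, Cs2CO3, DMF/H2O, rt
Reagents that add atoms: none
Why: Hydroboration of the exocyclic methylene should put boron on C11 and hydrogen on C9 from the face opposite the axial C10 methyl (setting C9), and B-alkyl Suzuki–Miyaura coupling with the alkenyl iodide retains the E geometry.

Step 13
Reactants: 18 coupled alcohol
Product: 19 acetate of 18
Conditions: Ac2O, 4-(dimethylamino)pyridine, pyridine, rt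
Reagents that add atoms: acetic anhydride, CC(=O)OC(C)=O
Why: Amine-catalysed acetylation (esterification) of the hindered axial secondary alcohol.

Step 14
Reactants: 19 acetal acetate
Product: 20 (1S,4S,4aR,8aS)-4-(acetyloxy)-5,5,8a-trimethyl-1-[(2E)-3-methylpenta-2,4-dien-1-yl]-1,4,4a,5,6,7,8,8a-octahydronaphthalene-2-carbaldehyde
Conditions: pyridinium p-toluenesulfonate (cat.), acetone/H2O, rt
Reagents that add atoms: water, O
Why: Mild acid-catalysed hydrolysis of the conjugated diethyl acetal to the enal, under buffered conditions that the allylic acetate and the diene should survive.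

Step 15
Reactants: 20 enal
Product: 21 (1S,4S,4aR,8aS)-4-(acetyloxy)-5,5,8a-trimethyl-1-[(2E)-3-methylpenta-2,4-dien-1-yl]-1,4,4a,5,6,7,8,8a-octahydronaphthalene-2-carboxylic acid
Conditions: NaClO2, NaH2PO4, 2-methylbut-2-ene, t-BuOH/H2O, 0 °C to rt
Reagents that add atoms: sodium chlorite, [Na+].[O-]Cl=O
Why: Pinnick (chlorite) oxidation of the enal to the acid, with the alkene scavenger keeping hypochlorous acid away from the diene.

**Compound list**

1 | β-cyclocitral (2,6,6-trimethylcyclohex-1-ene-1-carbaldehyde) | O=CC1=C(C)CCCC1(C)C | starting material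
2 | 1-(2,6,6-trimethylcyclohex-1-en-1-yl)ethan-1-ol (racemic) | CC(O)C1=C(C)CCCC1(C)C | intermediate
3 | 1-(2,6,6-trimethylcyclohex-1-en-1-yl)ethan-1-one | CC(=O)C1=C(C)CCCC1(C)C | intermediate
4 | tert-butyldimethyl{[1-(2,6,6-trimethylcyclohex-1-en-1-yl)ethenyl]oxy}silane | C=C(O[Si](C)(C)C(C)(C)C)C1=C(C)CCCC1(C)C | intermediate
5 | 4,4-diethoxybut-2-ynal | CCOC(OCC)C#CC=O | starting material
6 | (8aR)-4-[(tert-butyldimethylsilyl)oxy]-2-(diethoxymethyl)-5,5,8a-trimethyl-3,5,6,7,8,8a-hexahydronaphthalene-1-carbaldehyde | O=CC1=C(C(OCC)OCC)CC(O[Si](C)(C)C(C)(C)C)=C2C(C)(C)CCC[C@@]12C | intermediate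
7 | [(8aS)-4-[(tert-butyldimethylsilyl)oxy]-2-(diethoxymethyl)-5,5,8a-trimethyl-3,5,6,7,8,8a-hexahydronaphthalen-1-yl]methanol | OCC1=C(C(OCC)OCC)CC(O[Si](C)(C)C(C)(C)C)=C2C(C)(C)CCC[C@@]12C | intermediate
8 | [(8aS)-4-[(tert-butyldimethylsilyl)oxy]-2-(diethoxymethyl)-5,5,8a-trimethyl-3,5,6,7,8,8a-hexahydronaphthalen-1-yl]methyl acetate | CC(=O)OCC1=C(C(OCC)OCC)CC(O[Si](C)(C)C(C)(C)C)=C2C(C)(C)CCC[C@@]12C | intermediate
9 | [(4aR,8aR)-2-(diethoxymethyl)-5,5,8a-trimethyl-4-oxo-3,4,4a,5,6,7,8,8a-octahydronaphthalen-1-yl]methyl acetate | CC(=O)OCC1=C(C(OCC)OCC)CC(=O)[C@@H]2C(C)(C)CCC[C@@]12C | intermediate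
10 | (4aR,8aR)-3-(diethoxymethyl)-4a,8,8-trimethyl-4-methylidene-4a,5,6,7,8,8a-hexahydronaphthalen-1(4H)-one | C=C1C(C(OCC)OCC)=CC(=O)[C@@H]2C(C)(C)CCC[C@@]12C | intermediate
11 | (1S,4aR,8aR)-3-(diethoxymethyl)-4a,8,8-trimethyl-4-methylidene-1,4,4a,5,6,7,8,8a-octahydronaphthalen-1-ol | C=C1C(C(OCC)OCC)=C[C@H](O)[C@@H]2C(C)(C)CCC[C@@]12C | intermediate
12 | prop-2-yn-1-ol | OCC#C | starting material
13 | dimethyl[(1E)-3-(dimethylalumanyloxy)-2-methylprop-1-en-1-yl]alane | C[Al](C)OC/C(C)=C/[Al](C)C | intermediate
14 | (2E)-3-iodo-2-methylprop-2-en-1-ol | OC/C(C)=C/I | intermediate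
15 | (2E)-3-iodo-2-methylprop-2-enal | O=C/C(C)=C/I | intermediate
16 | (1E)-1-iodo-2-methylbuta-1,3-diene | C=C/C(C)=C/I | intermediate
17 | B-alkyl-9-borabicyclo[3.3.1]nonane from 11 (boron on C11; C6 oxygen carried as its 9-borabicyclononyl borinate) | B3(C[C@@H]1C(C(OCC)OCC)=C[C@H](OB5C6CCCC5CCC6)[C@@H]2C(C)(C)CCC[C@@]12C)C4CCCC3CCC4 | intermediate
18 | (1S,4S,4aS,8aR)-3-(diethoxymethyl)-4a,8,8-trimethyl-4-[(2E)-3-methylpenta-2,4-dien-1-yl]-1,4,4a,5,6,7,8,8a-octahydronaphthalen-1-ol | C=C/C(C)=C/C[C@@H]1C(C(OCC)OCC)=C[C@H](O)[C@@H]2C(C)(C)CCC[C@@]12C | intermediate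
19 | (1S,4S,4aS,8aR)-3-(diethoxymethyl)-4a,8,8-trimethyl-4-[(2E)-3-methylpenta-2,4-dien-1-yl]-1,4,4a,5,6,7,8,8a-octahydronaphthalen-1-yl acetate | C=C/C(C)=C/C[C@@H]1C(C(OCC)OCC)=C[C@H](OC(C)=O)[C@@H]2C(C)(C)CCC[C@@]12C | intermediate
20 | (1S,4S,4aR,8aS)-4-(acetyloxy)-5,5,8a-trimethyl-1-[(2E)-3-methylpenta-2,4-dien-1-yl]-1,4,4a,5,6,7,8,8a-octahydronaphthalene-2-carbaldehyde | C=C/C(C)=C/C[C@@H]1C(C=O)=C[C@H](OC(C)=O)[C@@H]2C(C)(C)CCC[C@@]12C | intermediate
21 | (1S,4S,4aR,8aS)-4-(acetyloxy)-5,5,8a-trimethyl-1-[(2E)-3-methylpenta-2,4-dien-1-yl]-1,4,4a,5,6,7,8,8a-octahydronaphthalene-2-carboxylic acid | C=C/C(C)=C/C[C@@H]1C(C(=O)O)=C[C@H](OC(C)=O)[C@@H]2C(C)(C)CCC[C@@]12C | target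

**Step count and risks**

Total step count: 15. Longest linear sequence: 12 steps (steps 1–8 and 12–15).

Steps most likely to fail:

Step 4. Facial discrimination at C10 may be poor, the silyl enol ether may add 1,2 to the boron-bound aldehyde instead of undergoing cycloaddition, or the Lewis acid may ionise the acetal. The fallback sets out from 4 and 5. The uncatalysed thermal Diels–Alder reaction (toluene, 80 °C), a known reaction type for 1-vinyl-2,6,6-trimethylcyclohexenes and acetylenic dienophiles, should give the racemic cycloadduct F1. Reduction as in step 5 should give the racemic alcohol F2. Esterification with (S)-methoxy(phenyl)acetic acid (N,N′-dicyclohexylcarbodiimide, 4-(dimethylamino)pyridine) should give two diastereomers, the (8aS) ester F3 and the (8aR) ester F4, to be separated by chromatography or crystallisation. F3 is then treated as in step 7, with the arylacetate as the leaving group, and comes back to the route at 10.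

Step 12. Transmetalation of the β-branched alkylborane next to the quaternary centre may be slow, with protodeboronation taking over. The fallback sets out from 11. Hydroboration as before and oxidation of 17 (NaBO3·4H2O) should give the diol F5. Selective iodination of the primary hydroxyl (I2, PPh3, imidazole) should give the iodide F6. Nickel-catalysed reductive cross-electrophile coupling of F6 with 16 (NiI2, 4,4′-di-tert-butyl-2,2′-bipyridine, Zn dust, N,N-dimethylacetamide), which tolerates the free hydroxyl, comes back to the route at 18.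

Step 7. Fluoride or adventitious hydroxide may cleave the acetate before elimination, or acetate may re-add to the dienone. The fallback sets out from 8. Buffered fluoride (Bu4NF, AcOH, THF, 0 °C) allows 9 to be isolated. Zerovalent palladium (Pd(PPh3)4, Et3N, THF, 50 °C) then ionises the allylic acetate to the π-allyl complex, and loss of the acidic C7 proton gives the diene (elimination of Tsuji–Trost type), coming back to the route at 10. This detour makes no compound outside the list (F0).

Further compounds
F1 | step 4 | racemic cycloadduct (racemate of 6) | O=CC1=C(C(OCC)OCC)CC(O[Si](C)(C)C(C)(C)C)=C2C(C)(C)CCCC12C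
F2 | step 4 | racemic alcohol (racemate of 7) | OCC1=C(C(OCC)OCC)CC(O[Si](C)(C)C(C)(C)C)=C2C(C)(C)CCCC12C
F3 | step 4 | (S)-methoxy(phenyl)acetate of the (8aS) alcohol | CO[C@H](C(=O)OCC1=C(C(OCC)OCC)CC(O[Si](C)(C)C(C)(C)C)=C2C(C)(C)CCC[C@@]12C)c1ccccc1
F4 | step 4 | (S)-methoxy(phenyl)acetate of the (8aR) alcohol | CO[C@H](C(=O)OCC1=C(C(OCC)OCC)CC(O[Si](C)(C)C(C)(C)C)=C2C(C)(C)CCC[C@]12C)c1ccccc1
F5 | step 12 | (1S,4S,4aS,8aR)-3-(diethoxymethyl)-4-(hydroxymethyl)-4a,8,8-trimethyl-1,4,4a,5,6,7,8,8a-octahydronaphthalen-1-ol | OC[C@@H]1C(C(OCC)OCC)=C[C@H](O)[C@@H]2C(C)(C)CCC[C@@]12C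
F6 | step 12 | (1S,4S,4aR,8aR)-3-(diethoxymethyl)-4-(iodomethyl)-4a,8,8-trimethyl-1,4,4a,5,6,7,8,8a-octahydronaphthalen-1-ol | IC[C@@H]1C(C(OCC)OCC)=C[C@H](O)[C@@H]2C(C)(C)CCC[C@@]12C
F0 | step 7 | none | none
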